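**Plan**

1. Numbering: vinyl C1=C2; pyran O1 and C3–C7 (Br on C6); linker C8, C9; cyclohexane C10–C15 (OH and Me on C11, Br on C14, Me2 on C15). Enabling feature: O1 lies between two methyl-bearing quaternary carbons, C3 and C7, whose carbon substituents C2 and C8 are cis, so the pyran is a 1,5-dimethyl-8-oxabicyclo[3.2.1]oct-6-ene with C2=C8 as the etheno bridge.
2. Retrosynthetic cuts: C1=C2 (Wittig); C4 methylene from a C4 ketone; C11–CH3 (Grignard); C8–C9 (C8 radical onto a 2-methylenecyclohexanone); C2=C8 (ozonolysis reversed); C6–Br (bromide 1,4-addition to a C4 enone); C3–C4 and C6–C7 (furan plus oxyallyl cation, [4+3]); C10–C15 (bromonium-initiated cyclisation of a β-keto ester).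
3. Forward, pyran half: the bridged pyranone forms first; it is desymmetrised, the carbonyl is moved from C5 to C4, bromide is added at C6, and the bridge is cut. The C4 oxygen then ties up the C2 arm as an acetonide, so only the C8 arm becomes the iodide.
4. Forward, union: the bromo enone is made separately, joined at C8–C9 and methylated at C11; C4 is then deoxygenated and the vinyl group is made last.
5. Stereochemistry: C3/C7 cis from the bicycle, absolute sense from a chiral lithium amide; C6 from exo attack on the bicycle; C14 from a Shi epoxide via a configurationally defined bromonium ion; C10 from hydrogen-atom transfer (thermodynamic epimer); C11 from equatorial Grignard attack.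

Key step: step 1

Assumption 1: the sense of enolisation by the (R,R)-amide in step 2 is assigned by analogy with related bridged ketones; if the antipode forms, the (S,S)-amide is used.
Assumption 2: the temporary C4 carbinol (steps 6–17) is drawn as the epimer from exo hydride delivery; its epimer would pass through the same steps, because C4 is oxidised in step 18.

**Route**

Step 1
Reactants: 1 2,5-dimethylfuran; 2 3-bromo-2-methoxyprop-1-ene
Product: 5 meso-1,5-dimethyl-8-oxabicyclo[3.2.1]oct-6-en-3-one, via 2-methoxyallyl cation 3 (not isolated), via enol ether 4 (not isolated)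
Conditions: AgO2CCF3, Na2CO3, 1 (excess), isopentane, 0 °C, dark; then 1 M HNO3, rt
Reagents that add atoms: water, O
Why: Silver(I) removes bromide from 2, and the 2-methoxyallyl cation (a three-carbon 2π partner) adds across the two α-carbons of the furan 4π system in a [4+3] cycloaddition that forms C3–C4 and C6–C7; proton loss gives enol ether 4, which dilute acid hydrolyses to 5. The closest known reaction type is the cycloaddition of 2-oxyallyl cations with furans to 8-oxabicyclo[3.2.1]oct-6-en-3-ones. Two rings close in the one event by two-point union of the cation termini with the furan α-carbons: the seven-membered carbocycle (C2, C3, C4, C5, C6, C7, C8) and, inside it, the oxygen-bridged six-membered pyranone (O1, C3–C7). The new stereocentres C3 and C7 are controlled by the ring itself, because the oxygen bridge can only span cis positions, so C2 and C8 are cis and the adduct is meso. The selectivity needed is cycloaddition over electrophilic substitution at a furan β-carbon and over hydrolysis of 2; the weakly electrophilic methoxy-stabilised cation, the raised HOMO of the dialkylfuran, the carbonate buffer and the excess of furan should secure it.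

Step 2
Reactants: 5 meso-1,5-dimethyl-8-oxabicyclo[3.2.1]oct-6-en-3-one
Product: 6 1,5-dimethyl-3-(trimethylsilyloxy)-8-oxabicyclo[3.2.1]octa-2,6-diene (single enantiomer; enol double bond C4=C5 on the side of the future C3)
Conditions: (R,R)-[PhCH(Me)]2NLi (from the amine and n-BuLi), TMSCl (in situ), THF, −100 °C
Reagents that add atoms: chlorotrimethylsilane, C[Si](C)(C)Cl
Why: Enantiotopic-group-selective deprotonation of the meso ketone by the C2-symmetric chiral lithium amide with internal silyl quench (asymmetric deprotonation) removes the exo proton at C4 only and so fixes the absolute configuration of C3 and C7, which the cycloaddition had set in relative terms.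

Step 3
Reactants: 6 the silyl enol ether
Product: 8 1,5-dimethyl-8-oxabicyclo[3.2.1]octa-2,6-dien-3-yl trifluoromethanesulfonate (C4=C5), via lithium enolate 7 (not isolated)
Conditions: MeLi, THF, 0 °C; then PhNTf2, −78 °C → rt
Reagents that add atoms: N-phenylbis(trifluoromethanesulfonimide), O=S(=O)(N(c1ccccc1)S(=O)(=O)C(F)(F)F)C(F)(F)F
Why: Methyllithium cleaves the silyl enol ether to the regiodefined lithium enolate 7 and N-phenyltriflimide sulfonylates it on oxygen (enol triflate formation), so the C4=C5 position of the double bond is carried over unchanged.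

Step 4
Reactants: 8 the enol triflate
Product: 9 1,5-dimethyl-8-oxabicyclo[3.2.1]octa-2,6-diene (double bonds C4=C5 and C2=C8)
Conditions: Pd(OAc)2 (5 mol%), PPh3, Bu3N, HCO2H, DMF, 60 °C
Reagents that add atoms: none
Why: Palladium-catalysed formate reduction of the enol triflate (oxidative addition, formate exchange, decarboxylation, reductive elimination) replaces OTf by H and leaves the desymmetrising C4=C5 alkene; the volatile diene is kept in solution.

Step 5
Reactants: 9 the diene
Product: 12 1,5-dimethyl-8-oxabicyclo[3.2.1]octa-3,6-dien-2-one (C4=O, C5=C6), via hydroperoxide 10 (not isolated), via peracetate 11 (not isolated)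
Conditions: O2, tetraphenylporphyrin (cat.), hν (white LED), CH2Cl2, 0 °C; then Ac2O, pyridine, DMAP (cat.), 0 °C → rt
Reagents that add atoms: oxygen, O=O
Why: Schenck ene reaction with singlet oxygen followed by Kornblum–DeLaMare dehydration of the peracetate: C6 holds the only allylic hydrogens, so oxygen must bond to C4 while the alkene moves to C5=C6, and because this path is concerted (unlike radical allylic oxidation through a symmetric allyl radical) the enantiomeric purity should be kept while the carbonyl group moves from C5 to C4.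

Step 6
Reactants: 12 the enone
Product: 15 4-exo-bromo-1,5-dimethyl-8-oxabicyclo[3.2.1]oct-6-en-2-endo-ol (C6–Br exo, C4–OH), via bromo silyl enol ether 13 (not isolated), via bromo ketone 14 (not isolated)
Conditions: TMSBr, CH2Cl2, −78 → −40 °C; then MeOH, CeCl3·7H2O, NaBH4, −78 °C
Reagents that add atoms: bromotrimethylsilane, C[Si](C)(C)Br
Why: Conjugate addition of bromide to the silyl-activated enone (halosilane 1,4-addition) should occur on the exo face, syn to the oxygen bridge and anti to the etheno bridge, which sets C6 with bromine cis to both methyl groups; methanolysis with Luche reduction in the same flask traps the labile β-bromo ketone as the carbinol before HBr can be lost again.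

Step 7
Reactants: 15 the bromo alcohol
Product: 17 5-bromo-2,6-bis(hydroxymethyl)-2,6-dimethyloxan-3-ol (hydroxymethyl groups cis; Br trans to them), via dialdehyde 16 (not isolated)
Conditions: O3, CH2Cl2/MeOH, −78 °C; Me2S; then NaBH4, 0 °C
Reagents that add atoms: ozone, [O-][O+]=O
Why: Ozonolysis of the strained C2=C8 alkene with reductive work-up turns the etheno bridge into two cis hydroxymethyl arms without touching C3, C6 or C7.

Step 8
Reactants: 17 the triol
Product: 18 (7-bromo-2,2,4a,6-tetramethylhexahydropyrano[3,2-d][1,3]dioxin-6-yl)methanol (acetonide over C4–O and C2–O; C8–OH free)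
Conditions: Me2C(OMe)2, PPTS (cat.), acetone, rt
Reagents that add atoms: 2,2-dimethoxypropane, COC(C)(C)OC
Why: Acid-catalysed transketalisation forms the six-membered acetonide on the only 1,3-diol of the triol (C4–OH with C2–OH, the 4,6-O-isopropylidene pattern of pyranosides), which tells the two arms apart by leaving only the C8 hydroxyl free.

Step 9
Reactants: 18 the acetonide alcohol
Product: 19 7-bromo-6-(iodomethyl)-2,2,4a,6-tetramethylhexahydropyrano[3,2-d][1,3]dioxine
Conditions: I2, PPh3, imidazole, toluene, 70 °C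
Reagents that add atoms: iodine, II
Why: Appel-type iodination (PPh3, I2, imidazole) converts the neopentylic primary alcohol into the iodide by SN2 displacement of the alkoxyphosphonium group, with heat needed because of the quaternary neighbour.

Step 10
Reactants: 20 ethyl 5-methylhex-4-enoate
Product: 21 ethyl 3-[(2S)-3,3-dimethyloxiran-2-yl]propanoate
Conditions: L-sorbose-derived Shi ketone (30 mol%), Oxone, K2CO3, Bu4NHSO4, MeCN/dimethoxymethane–aq. borate buffer, 0 °C
Reagents that add atoms: potassium peroxymonosulfate, [K+].[O-]S(=O)(=O)OO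
Why: Shi epoxidation: the chiral dioxirane transfers oxygen to the trisubstituted alkene through the spiro transition state, and the L-series ketone should give the (S)-epoxide, which is the source of C14.

Step 11
Reactants: 21 the epoxy ester; 22 prop-2-enyl acetate
Product: 24 prop-2-enyl 5-[(2S)-3,3-dimethyloxiran-2-yl]-3-oxopentanoate, via lithium enolate 23 (not isolated)
Conditions: 22, LiHMDS, THF, −78 °C; then 21, −78 → −30 °C; aq. NH4Cl
Reagents that add atoms: none
Why: Crossed Claisen condensation of the preformed lithium enolate 23 with the ethyl ester of 21 gives the β-keto ester as its enolate, the epoxide and the allyl ester enolate both being stable below −30 °C.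

Step 12
Reactants: 24 the epoxy keto ester
Product: 25 prop-2-enyl (6R)-6-bromo-7-hydroxy-7-methyl-3-oxooctanoate
Conditions: Li2NiBr4, THF, 0 °C → rt
Reagents that add atoms: dilithium tetrabromonickelate, [Li+].[Li+].[Ni+2].[Br-].[Br-].[Br-].[Br-]
Why: Soft bromide from Li2NiBr4 opens the epoxide by SN2 attack at the less substituted carbon with inversion, giving the (R)-configured secondary bromide beside the tertiary carbinol.

Step 13
Reactants: 25 the bromohydrin
Product: 26 prop-2-enyl (1R,3R)-3-bromo-2,2-dimethyl-6-oxocyclohexane-1-carboxylate (C1 epimerisable)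
Conditions: SnCl4, CH2Cl2, −78 → −20 °C
Reagents that add atoms: none
Why: The Lewis acid ionises the tertiary carbinol with anchimeric help from bromine to a configurationally defined bromonium ion, which the chelated β-keto ester enol opens at the tertiary carbon in a 6-endo cation–olefin cyclisation (bromonium-initiated cyclisation ended by a β-keto ester) that forms C10–C15 through a chair with bromine equatorial, C14 keeping its configuration and C10 remaining epimerisable.

Step 14
Reactants: 26 the cyclic keto ester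
Product: 29 (4R)-4-bromo-3,3-dimethyl-2-methylidenecyclohexan-1-one, via keto acid 27 (not isolated), via Mannich acid 28 (not isolated)
Conditions: Pd(PPh3)4 (3 mol%), morpholine, THF, 0 °C; then aq. CH2O, AcOH, rt → 45 °C
Reagents that add atoms: formaldehyde, C=O
Why: Palladium(0) transfers the allyl group to morpholine (Tsuji–Trost deallylation) and the freed β-keto acid undergoes a Mannich reaction with formaldehyde and morpholine followed by decarboxylative elimination, which turns C10 into the sp2 carbon of the exocyclic enone and adds C9.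

Step 15
Reactants: 19 the iodide; 29 the enone (2 equiv)
Product: 30 (2R,4R)-4-bromo-2-[2-(7-bromo-2,2,4a,6-tetramethylhexahydropyrano[3,2-d][1,3]dioxin-6-yl)ethyl]-3,3-dimethylcyclohexan-1-one
Conditions: (TMS)3SiH (slow addition), AIBN, benzene, 80 °C
Reagents that add atoms: none
Why: Giese reaction: the silyl radical abstracts iodine far faster than bromine, the primary C8 radical adds to the unhindered methylene carbon C9 of the enone, and hydrogen transfer from the silane to the C10 α-keto radical on the face away from the axial C15 methyl group should give the equatorial (also thermodynamic) side chain, cis to the C14 bromine.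

Step 16
Reactants: 30 the ketone
Product: 31 (1S,2R,4R)-4-bromo-2-[2-(7-bromo-2,2,4a,6-tetramethylhexahydropyrano[3,2-d][1,3]dioxin-6-yl)ethyl]-1,3,3-trimethylcyclohexan-1-ol
Conditions: MeMgBr, CeCl3 (anhydrous), THF, −78 °C
Reagents that add atoms: methylmagnesium bromide, C[Mg]Br
Why: Cerium-mediated Grignard addition without enolisation: the axial C15 methyl group blocks axial attack on the C11 carbonyl, so the methyl group should enter equatorially and the new hydroxyl is axial and cis to the C10 side chain, as in additions to 3,3,5-trimethylcyclohexanone.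

Step 17
Reactants: 31 the acetonide carbinol
Product: 32 (1S,2R,4R)-4-bromo-2-{2-[3-bromo-5-hydroxy-6-(hydroxymethyl)-2,6-dimethyloxan-2-yl]ethyl}-1,3,3-trimethylcyclohexan-1-ol (C2–OH, C4–OH, C11–OH)
Conditions: PPTS, MeOH, 40 °C
Reagents that add atoms: none
Why: Acid-catalysed transketalisation in methanol removes the acetonide, the tertiary alcohol, both secondary bromides and the ring ether being stable to PPTS.

Step 18
Reactants: 32 the triol
Product: 33 5-bromo-6-{2-[(1R,3R,6S)-3-bromo-6-hydroxy-2,2,6-trimethylcyclohexyl]ethyl}-2-(hydroxymethyl)-2,6-dimethyloxan-3-one (C4 ketone)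
Conditions: NaOCl (aq.), AcOH, 0 °C → rt
Reagents that add atoms: none
Why: Hypochlorite in acetic acid (Stevens oxidation) oxidises the secondary C4 alcohol much faster than the neopentylic primary C2 alcohol and cannot oxidise the tertiary one, which gives the C4 ketone needed for deoxygenation.

Step 19
Reactants: 33 the hydroxy ketone
Product: 34 the C4 tosylhydrazone of 33
Conditions: TsNHNH2, EtOH, AcOH (cat.), rt
Reagents that add atoms: 4-methylbenzenesulfonohydrazide, Cc1ccc(cc1)S(=O)(=O)NN
Why: Condensation of the ketone with tosylhydrazide to the tosylhydrazone runs without base, so the β-bromo ketone should not eliminate.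

Step 20
Reactants: 34 the tosylhydrazone
Product: 36 (1S,2R,4R)-4-bromo-2-{2-[(2S,3R,6S)-3-bromo-6-(hydroxymethyl)-2,6-dimethyloxan-2-yl]ethyl}-1,3,3-trimethylcyclohexan-1-ol, via tosylhydrazine 35 (not isolated)
Conditions: catecholborane, CHCl3, 0 °C; then NaOAc·3H2O, reflux
Reagents that add atoms: none
Why: Caglioti-type reduction in its catecholborane variant: hydride adds to C=N and acetate then induces loss of sulfinate and dinitrogen from the diazene to leave C4 as CH2, the C6 bromine being 1,3 to the reacting carbon and therefore not expelled, and the vinyl group not yet present to rearrange.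

Step 21
Reactants: 36 the diol
Product: 37 (2S,5R,6S)-5-bromo-6-{2-[(1R,3R,6S)-3-bromo-6-hydroxy-2,2,6-trimethylcyclohexyl]ethyl}-2,6-dimethyloxane-2-carbaldehyde
Conditions: Dess–Martin periodinane, NaHCO3, CH2Cl2, 0 °C → rt
Reagents that add atoms: none
Why: Dess–Martin oxidation of the primary alcohol gives the non-enolisable α-alkoxy aldehyde and leaves the tertiary alcohol.

Step 22
Reactants: 37 the aldehyde
Product: 38 (1S,2R,4R)-4-bromo-2-{2-[(2S,3R,6S)-3-bromo-6-ethenyl-2,6-dimethyloxan-2-yl]ethyl}-1,3,3-trimethylcyclohexan-1-ol (target)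
Conditions: Ph3PCH3Br, KHMDS, THF, −78 → 0 °C
Reagents that add atoms: methyltriphenylphosphonium bromide, C[P+](c1ccccc1)(c1ccccc1)c1ccccc1.[Br-]
Why: Wittig methylenation at low temperature, with one extra equivalent of ylide for the tertiary hydroxyl, makes the C1=C2 vinyl group last, so that it never meets ozone, radicals or borane.

**Compound list**

1 | 2,5-dimethylfuran | Cc1ccc(C)o1 | starting material
2 | 3-bromo-2-methoxyprop-1-ene | C=C(OC)CBr | starting material
3 | 2-methoxyallyl cation (trifluoroacetate) | C=C(OC)[CH2+].[O-]C(=O)C(F)(F)F | intermediate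
4 | 3-methoxy-1,5-dimethyl-8-oxabicyclo[3.2.1]octa-2,6-diene (racemic; one enantiomer drawn) | C2[C@]1(C)C=C(OC)C[C@](C)(C=2)O1 | intermediate
5 | meso-1,5-dimethyl-8-oxabicyclo[3.2.1]oct-6-en-3-one | C[C@@]12CC(=O)C[C@@](C)(C=C1)O2 | intermediate
6 | 1,5-dimethyl-3-(trimethylsilyloxy)-8-oxabicyclo[3.2.1]octa-2,6-diene (C4=C5 enol ether, single enantiomer) | C2[C@]1(C)C=C(O[Si](C)(C)C)C[C@](C)(C=2)O1 | intermediate
7 | lithium enolate corresponding to 6 | C2[C@]1(C)C=C([O-])C[C@](C)(C=2)O1.[Li+] | intermediate
8 | 1,5-dimethyl-8-oxabicyclo[3.2.1]octa-2,6-dien-3-yl trifluoromethanesulfonate | C2[C@]1(C)C=C(OS(=O)(=O)C(F)(F)F)C[C@](C)(C=2)O1 | intermediate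
9 | 1,5-dimethyl-8-oxabicyclo[3.2.1]octa-2,6-diene (C4=C5, C2=C8) | C2[C@]1(C)C=CC[C@](C)(C=2)O1 | intermediate
10 | 1,5-dimethyl-8-oxabicyclo[3.2.1]octa-3,6-dien-2-exo-yl hydroperoxide | C2[C@]1(C)[C@@H](OO)C=C[C@](C)(C=2)O1 | intermediate
11 | peracetate of 10 | C2[C@]1(C)[C@@H](OOC(C)=O)C=C[C@](C)(C=2)O1 | intermediate
12 | 1,5-dimethyl-8-oxabicyclo[3.2.1]octa-3,6-dien-2-one (C4=O, C5=C6) | C2[C@]1(C)C(=O)C=C[C@](C)(C=2)O1 | intermediate
13 | 4-exo-bromo-1,5-dimethyl-2-(trimethylsilyloxy)-8-oxabicyclo[3.2.1]octa-2,6-diene | C2[C@]1(C)C(O[Si](C)(C)C)=C[C@@H](Br)[C@](C)(C=2)O1 | intermediate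
14 | 4-exo-bromo-1,5-dimethyl-8-oxabicyclo[3.2.1]oct-6-en-2-one | C2[C@]1(C)C(=O)C[C@@H](Br)[C@](C)(C=2)O1 | intermediate
15 | 4-exo-bromo-1,5-dimethyl-8-oxabicyclo[3.2.1]oct-6-en-2-endo-ol | C2[C@]1(C)[C@H](O)C[C@@H](Br)[C@](C)(C=2)O1 | intermediate
16 | 5-bromo-3-hydroxy-2,6-dimethyloxane-2,6-dicarbaldehyde (formyl groups cis) | O=C[C@]1(C)[C@H](O)C[C@@H](Br)[C@](C)(C=O)O1 | intermediate
17 | 5-bromo-2,6-bis(hydroxymethyl)-2,6-dimethyloxan-3-ol | OC[C@]1(C)[C@H](O)C[C@@H](Br)[C@](C)(CO)O1 | intermediate
18 | (7-bromo-2,2,4a,6-tetramethylhexahydropyrano[3,2-d][1,3]dioxin-6-yl)methanol | CC1(C)OC[C@]2(C)[C@H](O1)C[C@@H](Br)[C@](C)(CO)O2 | intermediate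
19 | 7-bromo-6-(iodomethyl)-2,2,4a,6-tetramethylhexahydropyrano[3,2-d][1,3]dioxine | CC1(C)OC[C@]2(C)[C@H](O1)C[C@@H](Br)[C@](C)(CI)O2 | intermediate
20 | ethyl 5-methylhex-4-enoate | CCOC(=O)CCC=C(C)C | starting material
21 | ethyl 3-[(2S)-3,3-dimethyloxiran-2-yl]propanoate | CCOC(=O)CC[C@@H]1OC1(C)C | intermediate
22 | prop-2-enyl acetate | CC(=O)OCC=C | starting material
23 | lithium enolate of prop-2-enyl acetate | [Li+].[O-]C(=C)OCC=C | intermediate
24 | prop-2-enyl 5-[(2S)-3,3-dimethyloxiran-2-yl]-3-oxopentanoate | C=CCOC(=O)CC(=O)CC[C@@H]1OC1(C)C | intermediate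
25 | prop-2-enyl (6R)-6-bromo-7-hydroxy-7-methyl-3-oxooctanoate | C=CCOC(=O)CC(=O)CC[C@@H](Br)C(C)(C)O | intermediate
26 | prop-2-enyl (1R,3R)-3-bromo-2,2-dimethyl-6-oxocyclohexane-1-carboxylate | C=CCOC(=O)[C@@H]1C(C)(C)[C@H](Br)CCC1=O | intermediate
27 | (1R,3R)-3-bromo-2,2-dimethyl-6-oxocyclohexane-1-carboxylic acid | OC(=O)[C@@H]1C(C)(C)[C@H](Br)CCC1=O | intermediate
28 | (3R)-3-bromo-2,2-dimethyl-1-(morpholin-4-ylmethyl)-6-oxocyclohexane-1-carboxylic acid (C1 epimers) | OC(=O)C1(CN2CCOCC2)C(C)(C)[C@H](Br)CCC1=O | intermediate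
29 | (4R)-4-bromo-3,3-dimethyl-2-methylidenecyclohexan-1-one | C=C1C(C)(C)[C@H](Br)CCC1=O | intermediate
30 | (2R,4R)-4-bromo-2-[2-(7-bromo-2,2,4a,6-tetramethylhexahydropyrano[3,2-d][1,3]dioxin-6-yl)ethyl]-3,3-dimethylcyclohexan-1-one | CC1(C)OC[C@]2(C)[C@H](O1)C[C@@H](Br)[C@](C)(CC[C@@H]3C(C)(C)[C@H](Br)CCC3=O)O2 | intermediate
31 | (1S,2R,4R)-4-bromo-2-[2-(7-bromo-2,2,4a,6-tetramethylhexahydropyrano[3,2-d][1,3]dioxin-6-yl)ethyl]-1,3,3-trimethylcyclohexan-1-ol | CC1(C)OC[C@]2(C)[C@H](O1)C[C@@H](Br)[C@](C)(CC[C@@H]3C(C)(C)[C@H](Br)CC[C@]3(C)O)O2 | intermediate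
32 | (1S,2R,4R)-4-bromo-2-{2-[3-bromo-5-hydroxy-6-(hydroxymethyl)-2,6-dimethyloxan-2-yl]ethyl}-1,3,3-trimethylcyclohexan-1-ol | OC[C@]1(C)[C@H](O)C[C@@H](Br)[C@](C)(CC[C@@H]2C(C)(C)[C@H](Br)CC[C@]2(C)O)O1 | intermediate
33 | 5-bromo-6-{2-[(1R,3R,6S)-3-bromo-6-hydroxy-2,2,6-trimethylcyclohexyl]ethyl}-2-(hydroxymethyl)-2,6-dimethyloxan-3-one | OC[C@]1(C)C(=O)C[C@@H](Br)[C@](C)(CC[C@@H]2C(C)(C)[C@H](Br)CC[C@]2(C)O)O1 | intermediate
34 | tosylhydrazone of 33 at C4 | OC[C@]1(C)C(=NNS(=O)(=O)c3ccc(C)cc3)C[C@@H](Br)[C@](C)(CC[C@@H]2C(C)(C)[C@H](Br)CC[C@]2(C)O)O1 | intermediate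
35 | N'-alkyl tosylhydrazide from reduction of 34 (C4 epimers) | OC[C@]1(C)C(NNS(=O)(=O)c3ccc(C)cc3)C[C@@H](Br)[C@](C)(CC[C@@H]2C(C)(C)[C@H](Br)CC[C@]2(C)O)O1 | intermediate
36 | (1S,2R,4R)-4-bromo-2-{2-[(2S,3R,6S)-3-bromo-6-(hydroxymethyl)-2,6-dimethyloxan-2-yl]ethyl}-1,3,3-trimethylcyclohexan-1-ol | OC[C@]1(C)CC[C@@H](Br)[C@](C)(CC[C@@H]2C(C)(C)[C@H](Br)CC[C@]2(C)O)O1 | intermediate
37 | (2S,5R,6S)-5-bromo-6-{2-[(1R,3R,6S)-3-bromo-6-hydroxy-2,2,6-trimethylcyclohexyl]ethyl}-2,6-dimethyloxane-2-carbaldehyde | O=C[C@]1(C)CC[C@@H](Br)[C@](C)(CC[C@@H]2C(C)(C)[C@H](Br)CC[C@]2(C)O)O1 | intermediate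
38 | (1S,2R,4R)-4-bromo-2-{2-[(2S,3R,6S)-3-bromo-6-ethenyl-2,6-dimethyloxan-2-yl]ethyl}-1,3,3-trimethylcyclohexan-1-ol | C=C[C@]1(C)CC[C@@H](Br)[C@](C)(CC[C@@H]2C(C)(C)[C@H](Br)CC[C@]2(C)O)O1 | target

**Step count and risks**

Total: 22 steps. Longest linear sequence: 17 steps (steps 1–9, then 15–22). The enone 29 takes 5 steps (10–14).

Steps most likely to fail:

1. Step 13 (bromonium cyclisation). The ketone oxygen rather than the enol carbon may capture the bromonium ion, HBr may be lost to an allylic bromide, or bromonium transfer may erode the enantiomeric purity. The fallback changes how the cation is made. It sets out from 25 and returns at 26. Concentrated HCl converts the tertiary carbinol of 25 into the tertiary chloride prop-2-enyl (6R)-6-bromo-7-chloro-7-methyl-3-oxooctanoate F1. This is ionised by solvolysis in hexafluoroisopropanol at rt, without Lewis acid and with the keto ester enol free, to give 26.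

2. Step 15 (radical union). Hydrogen transfer to the C8 radical may precede its addition, a 1,5-hydrogen shift from the acetonide C–H bonds may quench it, bromine may be abstracted beside iodine, or the enone may oligomerise. The fallback replaces the radical addition by a polar olefination. It sets out from 29 and 18 and returns at 32.
   - Conjugate addition of 1-phenyl-1H-tetrazole-5-thiol to 29 (Et3N cat.) gives the sulfide ketone (2R,4R)-4-bromo-3,3-dimethyl-2-{[(1-phenyl-1H-tetrazol-5-yl)sulfanyl]methyl}cyclohexan-1-one F2.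
   - MeMgBr/CeCl3, as in step 16, gives the sulfide carbinol F3.
   - Ammonium molybdate/H2O2 gives the sulfone F4.
   - TESOTf/2,6-lutidine gives the triethylsilyl ether F5.
   - Dess–Martin oxidation of 18 gives the aldehyde 7-bromo-2,2,4a,6-tetramethylhexahydropyrano[3,2-d][1,3]dioxine-6-carbaldehyde F6.
   - Julia–Kocienski olefination of F6 with the potassium salt of F5 (KHMDS, THF, −78 °C) gives the (E)-C8=C9 alkene F7.
   - Diimide (2-nitrobenzenesulfonylhydrazide, Et3N) saturates the alkene to the silyl ether acetonide F8 without touching the C–Br bonds.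
   - CSA in methanol removes the silyl ether and the acetonide together to give 32.

3. Step 5 (singlet-oxygen ene reaction). The ene reaction of the cis-disubstituted ring alkene may be too slow, so that photo-oxidation of the strained C2=C8 alkene or decomposition of the hydroperoxide competes. The fallback puts oxygen on C4 first and makes the alkene afterwards. It sets out from 6 and returns at 12. Rubottom oxidation of 6 (mCPBA, then dilute acid) gives the α-hydroxy ketone 2-exo-hydroxy-1,5-dimethyl-8-oxabicyclo[3.2.1]oct-6-en-3-one F9. Tosylhydrazide gives its tosylhydrazone F10. A Shapiro reaction (n-BuLi, 3.3 equiv, THF, −78 → 0 °C, then water) gives the allylic alcohol 1,5-dimethyl-8-oxabicyclo[3.2.1]octa-3,6-dien-2-exo-ol F11 with the C5=C6 double bond. MnO2 oxidises F11 to 12.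

Further compounds
F1 | step 13 | prop-2-enyl (6R)-6-bromo-7-chloro-7-methyl-3-oxooctanoate | C=CCOC(=O)CC(=O)CC[C@@H](Br)C(C)(C)Cl
F2 | step 15 | (2R,4R)-4-bromo-3,3-dimethyl-2-{[(1-phenyl-1H-tetrazol-5-yl)sulfanyl]methyl}cyclohexan-1-one | c1ccccc1-n1nnnc1SC[C@@H]1C(C)(C)[C@H](Br)CCC1=O
F3 | step 15 | (1S,2R,4R)-4-bromo-1,3,3-trimethyl-2-{[(1-phenyl-1H-tetrazol-5-yl)sulfanyl]methyl}cyclohexan-1-ol | c1ccccc1-n1nnnc1SC[C@@H]1C(C)(C)[C@H](Br)CC[C@]1(C)O
F4 | step 15 | (1S,2R,4R)-4-bromo-1,3,3-trimethyl-2-{[(1-phenyl-1H-tetrazol-5-yl)sulfonyl]methyl}cyclohexan-1-ol | c1ccccc1-n1nnnc1S(=O)(=O)C[C@@H]1C(C)(C)[C@H](Br)CC[C@]1(C)O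
F5 | step 15 | triethylsilyl ether of F4 | c1ccccc1-n1nnnc1S(=O)(=O)C[C@@H]1C(C)(C)[C@H](Br)CC[C@]1(C)O[Si](CC)(CC)CC
F6 | step 15 | 7-bromo-2,2,4a,6-tetramethylhexahydropyrano[3,2-d][1,3]dioxine-6-carbaldehyde | CC1(C)OC[C@]2(C)[C@H](O1)C[C@@H](Br)[C@](C)(C=O)O2
F7 | step 15 | (E)-C8=C9 alkene from F5 and F6 (acetonide, triethylsilyl ether) | CC1(C)OC[C@]2(C)[C@H](O1)C[C@@H](Br)[C@](C)(/C=C/[C@@H]3C(C)(C)[C@H](Br)CC[C@]3(C)O[Si](CC)(CC)CC)O2
F8 | step 15 | triethylsilyl ether of 31 | CC1(C)OC[C@]2(C)[C@H](O1)C[C@@H](Br)[C@](C)(CC[C@@H]3C(C)(C)[C@H](Br)CC[C@]3(C)O[Si](CC)(CC)CC)O2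
F9 | step 5 | 2-exo-hydroxy-1,5-dimethyl-8-oxabicyclo[3.2.1]oct-6-en-3-one | C2[C@]1(C)[C@@H](O)C(=O)C[C@](C)(C=2)O1
F10 | step 5 | tosylhydrazone of F9 | C2[C@]1(C)[C@@H](O)C(=NNS(=O)(=O)c3ccc(C)cc3)C[C@](C)(C=2)O1
F11 | step 5 | 1,5-dimethyl-8-oxabicyclo[3.2.1]octa-3,6-dien-2-exo-ol | C2[C@]1(C)[C@@H](O)C=C[C@](C)(C=2)O1
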